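The target is cut at both aryl–carbonyl bonds of its two-carbon diketone, so that a 1,2-dicarbonyl dication equivalent is joined to two aryl anions. The step uses the fact that C6 of the chromene benzo ring (ring A) sits between the oxygen-bearing carbons C5 and C7, which makes it the one site lithiated between two acetal ethers, and that this dione carries ring A on one end and the 4-methoxyphenyl ring on the other. In one flask, step 4 forms both bonds and delivers the complete benzil. Its precursor is a mirror-symmetric phloroglucinol tris-ether, two MOM ethers and one TIPS ether; the pyran ring is added afterwards.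

Key step: step 4

Remark: chromene numbering is used for the target (O1, C2 with two methyls, C3=C4, C5–OMe, C6–dione, C7–OH, C8–H); 19 has no stereocentre, so no stereocontrol is needed, and commercial phloroglucinol dihydrate is assumed to be dried before use.

Step 1
Reactants: 1 phloroglucinol (benzene-1,3,5-triol)
Product: 2 5-(triisopropylsilyloxy)benzene-1,3-diol
Conditions: TIPSCl (1 equiv), imidazole, DMF, 0 °C → rt; 1 in threefold excess
Reagents that add atoms: triisopropylsilyl chloride (TIPSCl), CC(C)[Si](Cl)(C(C)C)C(C)C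
Why: Silyl ether formation (nucleophilic substitution at silicon) on an excess of the cheap triol should stop largely at the mono-ether, since the bulky TIPS group slows a second silylation and unreacted 1 is washed out with water.

Step 2
Reactants: 2 5-(triisopropylsilyloxy)benzene-1,3-diol
Product: 3 [3,5-bis(methoxymethoxy)phenoxy]triisopropylsilane
Conditions: MOMCl, i-Pr2NEt, CH2Cl2, 0 °C → rt
Reagents that add atoms: chloromethyl methyl ether (MOMCl), COCCl
Why: Double Williamson-type O-alkylation of the two remaining phenols by the reactive α-chloro ether under mild amine-base conditions that leave the aryl TIPS ether intact.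

Step 3
Reactants: 4 4-bromoanisole
Product: 5 4-methoxyphenylmagnesium bromide
Conditions: Mg, I2 (cat.), THF, reflux
Reagents that add atoms: magnesium, [Mg]
Why: Grignard reagent formation by insertion of magnesium into the aryl C–Br bond, to which the methoxy group is inert.

Step 4
Reactants: 3 [3,5-bis(methoxymethoxy)phenoxy]triisopropylsilane; 6 1,4-dimethylpiperazine-2,3-dione; 5 4-methoxyphenylmagnesium bromide
Product: 10 1-[2,6-bis(methoxymethoxy)-4-(triisopropylsilyloxy)phenyl]-2-(4-methoxyphenyl)ethane-1,2-dione, via aryllithium 7 (not isolated), via lithium hemiaminal alkoxide 8 (not isolated), via bis-hemiaminal dialkoxide 9 (not isolated)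
Conditions: n-BuLi, THF, 0 °C; then 6 (suspension in THF), –78 °C; then 5, –78 °C → rt; then 1 M aq. HCl, 0 °C, short contact
Reagents that add atoms: none
Why: n-BuLi is held by both MOM acetal oxygens and removes the proton at C4 of 3 (directed ortho-metalation), and aryllithium 7 adds to one lactam carbonyl of 6 to give the N,O-chelated lithium hemiaminal alkoxide 8, which should not collapse at –78 °C, so no ketone is exposed. The second lactam carbonyl then takes the unhindered Grignard reagent 5 to give dialkoxide 9, and cold dilute acid protonates both hemiaminals, which expel N,N'-dimethylethane-1,2-diamine and leave the 1,2-diketone 10 with both aryl–carbonyl bonds made. The closest known reaction type is the stepwise addition of two different organometallic reagents to an N,N'-dialkyl oxamide (here the cyclic piperazinedione) to give unsymmetrical benzils, which rests on the same persistent tetrahedral adducts as ketone synthesis from N-methoxy-N-methylamides. No ring is closed and 10 has no stereocentre (the hemiaminal centres of 8 and 9 are lost on hydrolysis). Two selectivities are needed: the site of lithiation, secured because the mirror symmetry of 3 leaves C4 as the only carbon between two chelating acetals while the bulky, non-coordinating TIPS ether guards C2 and C6; and one addition per carbonyl, secured by the persistence of the alkoxide adducts and by sending the hindered aryllithium first to the still unencumbered dione.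

Step 5
Reactants: 10 1-[2,6-bis(methoxymethoxy)-4-(triisopropylsilyloxy)phenyl]-2-(4-methoxyphenyl)ethane-1,2-dione
Product: 11 1-[4-hydroxy-2,6-bis(methoxymethoxy)phenyl]-2-(4-methoxyphenyl)ethane-1,2-dione
Conditions: Bu4NF, AcOH, THF, 0 °C
Reagents that add atoms: none
Why: Fluoride-mediated desilylation driven by the strong Si–F bond, with AcOH buffering the acidic para-acyl phenoxide so that the base-sensitive 1,2-diketone and both MOM acetals should be spared.

Step 6
Reactants: 11 1-[4-hydroxy-2,6-bis(methoxymethoxy)phenyl]-2-(4-methoxyphenyl)ethane-1,2-dione; 12 3-chloro-3-methylbut-1-yne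
Product: 13 1-[2,6-bis(methoxymethoxy)-4-(2-methylbut-3-yn-2-yloxy)phenyl]-2-(4-methoxyphenyl)ethane-1,2-dione
Conditions: DBU, CuCl2·2H2O (1 mol%), MeCN, 0 °C → rt
Reagents that add atoms: none
Why: Copper-catalysed propargylic substitution, in which the phenoxide attacks the copper-bound allenylidene derived from tertiary chloride 12, should give the aryl 1,1-dimethylpropargyl ether at low temperature without C-alkylation.

Step 7
Reactants: 13 1-[2,6-bis(methoxymethoxy)-4-(2-methylbut-3-yn-2-yloxy)phenyl]-2-(4-methoxyphenyl)ethane-1,2-dione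
Product: 14 1-[2-hydroxy-6-(methoxymethoxy)-4-(2-methylbut-3-yn-2-yloxy)phenyl]-2-(4-methoxyphenyl)ethane-1,2-dione
Conditions: MgBr2·OEt2, Et2O/CH2Cl2, 0 °C → rt; then cold 0.5 M aq. HCl
Reagents that add atoms: none
Why: Chelation-assisted Lewis-acid cleavage of an aryl MOM acetal, in which magnesium bound between the neighbouring ketone oxygen and one ortho acetal oxygen activates that CH2 toward bromide, and the magnesium aryloxide chelate so formed occupies the carbonyl so that the second MOM ether should stay.

Step 8
Reactants: 14 1-[2-hydroxy-6-(methoxymethoxy)-4-(2-methylbut-3-yn-2-yloxy)phenyl]-2-(4-methoxyphenyl)ethane-1,2-dione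
Product: 17 1-[5-hydroxy-7-(methoxymethoxy)-2,2-dimethyl-2H-chromen-6-yl]-2-(4-methoxyphenyl)ethane-1,2-dione, via allenylphenol 15 (not isolated), via ortho-quinone methide 16 (not isolated)
Conditions: o-xylene, 140 °C
Reagents that add atoms: none
Why: Aromatic propargyl Claisen rearrangement ([3,3]-sigmatropic shift), enolisation to 15, 1,5-hydrogen shift to 16 and oxa-6π electrocyclisation close the pyran ring, and the hydrogen bond from the C2 hydroxyl to the neighbouring ketone, kept intact in the non-polar solvent, should raise the double-bond character of C3–C4 so that the shift goes to C3 and not to C5; no stereocentre is formed.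

Step 9
Reactants: 17 1-[5-hydroxy-7-(methoxymethoxy)-2,2-dimethyl-2H-chromen-6-yl]-2-(4-methoxyphenyl)ethane-1,2-dione
Product: 18 1-[5-methoxy-7-(methoxymethoxy)-2,2-dimethyl-2H-chromen-6-yl]-2-(4-methoxyphenyl)ethane-1,2-dione
Conditions: MeI, K2CO3, DMF, rt → 40 °C
Reagents that add atoms: iodomethane (MeI), CI
Why: Williamson O-methylation of the chelated 5-hydroxyl, which should run cleanly because the diaryl diketone has no enolisable hydrogen and the MOM acetal is stable to base.

Step 10
Reactants: 18 1-[5-methoxy-7-(methoxymethoxy)-2,2-dimethyl-2H-chromen-6-yl]-2-(4-methoxyphenyl)ethane-1,2-dione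
Product: 19 1-(7-hydroxy-5-methoxy-2,2-dimethyl-2H-chromen-6-yl)-2-(4-methoxyphenyl)ethane-1,2-dione
Conditions: p-TsOH·H2O (cat.), MeOH, 40 °C
Reagents that add atoms: none
Why: Acid-catalysed acetal exchange with methanol removes the last MOM group, whose cleavage is helped by the ortho ketone, under conditions mild enough for the aryl methyl ethers and the chromene double bond.

Compound list
1 | phloroglucinol (benzene-1,3,5-triol) | Oc1cc(O)cc(O)c1 | starting material
2 | 5-(triisopropylsilyloxy)benzene-1,3-diol | CC(C)[Si](Oc1cc(O)cc(O)c1)(C(C)C)C(C)C | intermediate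
3 | [3,5-bis(methoxymethoxy)phenoxy]triisopropylsilane | CC(C)[Si](Oc1cc(OCOC)cc(OCOC)c1)(C(C)C)C(C)C | intermediate
4 | 4-bromoanisole | COc1ccc(Br)cc1 | starting material
5 | 4-methoxyphenylmagnesium bromide (THF solution) | COc1ccc([Mg]Br)cc1 | intermediate
6 | 1,4-dimethylpiperazine-2,3-dione | CN1CCN(C)C(=O)C1=O | starting material
7 | [2,6-bis(methoxymethoxy)-4-(triisopropylsilyloxy)phenyl]lithium (aryllithium, not isolated) | [Li]c1c(OCOC)cc(O[Si](C(C)C)(C(C)C)C(C)C)cc1OCOC | intermediate
8 | lithium 2-[2,6-bis(methoxymethoxy)-4-(triisopropylsilyloxy)phenyl]-1,4-dimethyl-3-oxopiperazin-2-olate (racemic, not isolated) | CC(C)[Si](Oc1cc(OCOC)c(C2([O-])N(C)CCN(C)C2=O)c(OCOC)c1)(C(C)C)C(C)C.[Li+] | intermediate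
9 | lithium bromomagnesium 2-[2,6-bis(methoxymethoxy)-4-(triisopropylsilyloxy)phenyl]-3-(4-methoxyphenyl)-1,4-dimethylpiperazine-2,3-diolate (diastereomer mixture, not isolated) | CC(C)[Si](Oc1cc(OCOC)c(C2([O-])N(C)CCN(C)C2([O-])c2ccc(OC)cc2)c(OCOC)c1)(C(C)C)C(C)C.[Li+].[Mg+2].[Br-] | intermediate
10 | 1-[2,6-bis(methoxymethoxy)-4-(triisopropylsilyloxy)phenyl]-2-(4-methoxyphenyl)ethane-1,2-dione | COCOc1cc(O[Si](C(C)C)(C(C)C)C(C)C)cc(OCOC)c1C(=O)C(=O)c1ccc(OC)cc1 | intermediate
11 | 1-[4-hydroxy-2,6-bis(methoxymethoxy)phenyl]-2-(4-methoxyphenyl)ethane-1,2-dione | COCOc1cc(O)cc(OCOC)c1C(=O)C(=O)c1ccc(OC)cc1 | intermediate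
12 | 3-chloro-3-methylbut-1-yne | CC(C)(Cl)C#C | starting material
13 | 1-[2,6-bis(methoxymethoxy)-4-(2-methylbut-3-yn-2-yloxy)phenyl]-2-(4-methoxyphenyl)ethane-1,2-dione | COCOc1cc(OC(C)(C)C#C)cc(OCOC)c1C(=O)C(=O)c1ccc(OC)cc1 | intermediate
14 | 1-[2-hydroxy-6-(methoxymethoxy)-4-(2-methylbut-3-yn-2-yloxy)phenyl]-2-(4-methoxyphenyl)ethane-1,2-dione | COCOc1cc(OC(C)(C)C#C)cc(O)c1C(=O)C(=O)c1ccc(OC)cc1 | intermediate
15 | 1-[2,4-dihydroxy-6-(methoxymethoxy)-3-(3-methylbuta-1,2-dien-1-yl)phenyl]-2-(4-methoxyphenyl)ethane-1,2-dione (allenylphenol, not isolated) | COCOc1cc(O)c(C=C=C(C)C)c(O)c1C(=O)C(=O)c1ccc(OC)cc1 | intermediate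
16 | 1-[2-hydroxy-6-(methoxymethoxy)-3-(3-methylbut-2-en-1-ylidene)-4-oxocyclohexa-1,5-dien-1-yl]-2-(4-methoxyphenyl)ethane-1,2-dione (ortho-quinone methide, vinyl group cis to the ring carbonyl, not isolated) | COCOC1=CC(=O)/C(=C\C=C(C)C)C(O)=C1C(=O)C(=O)c1ccc(OC)cc1 | intermediate
17 | 1-[5-hydroxy-7-(methoxymethoxy)-2,2-dimethyl-2H-chromen-6-yl]-2-(4-methoxyphenyl)ethane-1,2-dione | COc1ccc(C(=O)C(=O)c2c(OCOC)cc3c(c2O)C=CC(C)(C)O3)cc1 | intermediate
18 | 1-[5-methoxy-7-(methoxymethoxy)-2,2-dimethyl-2H-chromen-6-yl]-2-(4-methoxyphenyl)ethane-1,2-dione | COc1ccc(C(=O)C(=O)c2c(OCOC)cc3c(c2OC)C=CC(C)(C)O3)cc1 | intermediate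
19 | 1-(7-hydroxy-5-methoxy-2,2-dimethyl-2H-chromen-6-yl)-2-(4-methoxyphenyl)ethane-1,2-dione | COc1ccc(C(=O)C(=O)c2c(O)cc3c(c2OC)C=CC(C)(C)O3)cc1 | target

Total step count: 10
Longest linear sequence: 9 steps (steps 1, 2 and 4 to 10; step 3 is a side branch that feeds step 4)

Steps most likely to fail

Step 4. What may go wrong: the hindered aryllithium may add sluggishly, or the first adduct may break down before the Grignard reagent arrives, so that over-addition and keto-amide formation erode the mixed diketone. The fallback sets out from 3 and comes back at 10. Compound 3 is lithiated as before and quenched with I2 to give [4-iodo-3,5-bis(methoxymethoxy)phenoxy]triisopropylsilane F1. Sonogashira coupling of this iodide with commercial 4-ethynylanisole (PdCl2(PPh3)2, CuI, Et3N, DMF, 70 °C) should give the diarylalkyne [3,5-bis(methoxymethoxy)-4-[(4-methoxyphenyl)ethynyl]phenoxy]triisopropylsilane F2. Oxidation of the triple bond with KMnO4 buffered by NaHCO3 and MgSO4 in aqueous acetone at rt should then give 10. In this variant the two aryl–carbon bonds come from a lithiation/cross-coupling pair on an alkyne, and the two carbonyl oxygens are introduced afterwards.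

Step 8. What may go wrong: part of the sigmatropic shift may run to C5 instead of C3 (poor site selectivity), leaving a mixture of regioisomeric chromenes. The fallback sets out from 13 and comes back at 19. The mirror-symmetric bis-acetal 13, whose two ortho sites are equivalent, is heated in o-xylene at 140 °C and can give only 1-[5,7-bis(methoxymethoxy)-2,2-dimethyl-2H-chromen-6-yl]-2-(4-methoxyphenyl)ethane-1,2-dione F3. p-TsOH·H2O in MeOH removes both acetals to give 1-(5,7-dihydroxy-2,2-dimethyl-2H-chromen-6-yl)-2-(4-methoxyphenyl)ethane-1,2-dione F4. TIPSCl and imidazole in DMF should silylate the less crowded 7-hydroxyl, since the 5-hydroxyl is wedged between the acyl group and the C4–H of the pyran ring, to give 1-[5-hydroxy-2,2-dimethyl-7-(triisopropylsilyloxy)-2H-chromen-6-yl]-2-(4-methoxyphenyl)ethane-1,2-dione F5. MeI and K2CO3 in DMF methylate the 5-hydroxyl to give 1-[5-methoxy-2,2-dimethyl-7-(triisopropylsilyloxy)-2H-chromen-6-yl]-2-(4-methoxyphenyl)ethane-1,2-dione F6, and Bu4NF/AcOH in THF then gives 19. The two oxygens are told apart by steric bulk after an unambiguous ring closure, not by the direction of the rearrangement.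

Step 7. What may go wrong: the Lewis acid may strip both acetals, or stop short, so that mono-cleavage is not clean. The fallback sets out from 13 and comes back at 14. Both MOM groups are removed on purpose with p-TsOH·H2O in MeOH at rt to give 1-[2,6-dihydroxy-4-(2-methylbut-3-yn-2-yloxy)phenyl]-2-(4-methoxyphenyl)ethane-1,2-dione F7. One MOM group is put back with MOMCl (1 equiv) and i-Pr2NEt in CH2Cl2 at 0 °C. Once one hydroxyl is alkylated, the other is locked in the hydrogen bond to the ketone and should resist a second alkylation, so 14 is reached by selective protection instead of selective deprotection.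

Further compounds
F1 | step 4 | [4-iodo-3,5-bis(methoxymethoxy)phenoxy]triisopropylsilane | COCOc1cc(O[Si](C(C)C)(C(C)C)C(C)C)cc(OCOC)c1I
F2 | step 4 | [3,5-bis(methoxymethoxy)-4-[(4-methoxyphenyl)ethynyl]phenoxy]triisopropylsilane | COCOc1cc(O[Si](C(C)C)(C(C)C)C(C)C)cc(OCOC)c1C#Cc1ccc(OC)cc1
F3 | step 8 | 1-[5,7-bis(methoxymethoxy)-2,2-dimethyl-2H-chromen-6-yl]-2-(4-methoxyphenyl)ethane-1,2-dione | COc1ccc(C(=O)C(=O)c2c(OCOC)cc3c(c2OCOC)C=CC(C)(C)O3)cc1
F4 | step 8 | 1-(5,7-dihydroxy-2,2-dimethyl-2H-chromen-6-yl)-2-(4-methoxyphenyl)ethane-1,2-dione | COc1ccc(C(=O)C(=O)c2c(O)cc3c(c2O)C=CC(C)(C)O3)cc1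
F5 | step 8 | 1-[5-hydroxy-2,2-dimethyl-7-(triisopropylsilyloxy)-2H-chromen-6-yl]-2-(4-methoxyphenyl)ethane-1,2-dione | COc1ccc(C(=O)C(=O)c2c(O[Si](C(C)C)(C(C)C)C(C)C)cc3c(c2O)C=CC(C)(C)O3)cc1
F6 | step 8 | 1-[5-methoxy-2,2-dimethyl-7-(triisopropylsilyloxy)-2H-chromen-6-yl]-2-(4-methoxyphenyl)ethane-1,2-dione | COc1ccc(C(=O)C(=O)c2c(O[Si](C(C)C)(C(C)C)C(C)C)cc3c(c2OC)C=CC(C)(C)O3)cc1
F7 | step 7 | 1-[2,6-dihydroxy-4-(2-methylbut-3-yn-2-yloxy)phenyl]-2-(4-methoxyphenyl)ethane-1,2-dione | Oc1cc(OC(C)(C)C#C)cc(O)c1C(=O)C(=O)c1ccc(OC)cc1
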